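**Retrosynthetic overview**

1. Ring B (C5–C10) comes from (R)-carvone; ring A (C10–C1–C2–C3–C4–C5) is disconnected last, at the C3–C4 bond.
2. Enabling feature: C4 is the α-carbon of the C19 lactone carbonyl and lies 1,3 to C10 across C5 inside the δ-lactone ring C4–C19–O–C20–C10–C5, which is cis-fused to ring B. An α C1–C3 arm on C10 is axial on that ring, so the C4 enolate can only be alkylated in a bridging sense.
3. Before it: δ-lactone from the 19,20-diol; oxirane by 6β-OH-directed epoxidation of C8=C17; tetrahydrofuran and oxolane by oxidative cyclisation of 9α-OH onto C13=C16 followed by transacetalisation; 9α-OH and C6=O by singlet-oxygen cycloaddition and Kornblum–DeLaMare rearrangement of a ring-B diene (dienyl triflate plus alkylzinc).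
4. The C10 quaternary centre comes from double α′-alkylation of carvone (C20 first, then the C1–C3 arm anti to the C5 substituent); C19 from hydroboration of the isopropenyl group.
5. Ring order: ring B (carvone) → tetrahydrofuran and oxolane (step 10) → oxirane (step 13) → δ-lactone (step 18) → ring A (step 19).

Key step: step 19

Remark: locants are those of labdane (ring A = C1–C5 and C10; ring B = C5–C10; side chain C11–C16; C17 on C8; C18 and C19 on C4; C20 on C10), with α/β as in the target. C4 (compounds 6–30) and C15 (compounds 20–34) are carried as epimer mixtures and left undefined in the SMILES; the first is fixed in step 19, the second removed in step 22.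

**Route**

Step 1
Reactants: 1 (R)-(−)-carvone
Product: 3 10-(benzyloxymethyl)carvone (C20 trans to the C5 isopropenyl group), via lithium enolate 2 (not isolated)
Conditions: LiN(i-Pr)2 (LDA), THF, −78 °C; BnOCH2Cl, −78 → −20 °C
Reagents that add atoms: benzyl chloromethyl ether, ClCOCc1ccccc1
Why: Kinetic α′-enolate alkylation of carvone with an α-chloro ether should place C20 on C10 (carvone C6) trans to the isopropenyl group, a centre that is enolised again in step 2.

Step 2
Reactants: 3 10-(benzyloxymethyl)carvone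
Product: 5 C10-quaternary enone (C20 β; silyloxypropyl arm C1–C3 α), via lithium enolate 4 (not isolated)
Conditions: LiN(i-Pr)2 (LDA), THF/DMPU, −78 °C; I(CH2)3OTBS, −78 → 0 °C
Reagents that add atoms: tert-butyl(3-iodopropoxy)dimethylsilane, ICCCO[Si](C)(C)C(C)(C)C
Why: Second α′-alkylation of the tertiary enolate, in which the iodide should approach anti to the C5 isopropenyl group as is usual for 6-substituted carvones, so that the arm ends α and C20 β at the quaternary C10.

Step 3
Reactants: 5 C10-quaternary enone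
Product: 7 C19 primary alcohol, via B-alkyl-9-BBN adduct 6 (not isolated)
Conditions: 9-BBN, THF, 0 → 23 °C; H2O2, aq. NaHCO3, 0 °C
Reagents that add atoms: hydrogen peroxide, OO
Why: Anti-Markovnikov hydroboration–oxidation (Brown) should touch only the 1,1-disubstituted isopropenyl alkene, the conjugated and neopentyl-flanked enone being inert to 9-BBN; the new C4 centre need not be controlled because it is enolised in step 19.

Step 4
Reactants: 7 C19 primary alcohol
Product: 8 C19 benzyl ether
Conditions: BnOC(=NH)CCl3, TfOH (cat.), CH2Cl2/cyclohexane, 0 °C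
Reagents that add atoms: benzyl 2,2,2-trichloroacetimidate, N=C(OCc1ccccc1)C(Cl)(Cl)Cl
Why: Acid-catalysed imidate benzylation protects the alcohol without a base, so the enone is not enolised and the primary silyl ether should survive.

Step 5
Reactants: 8 C19 benzyl ether
Product: 10 dienyl triflate (C9–OTf; C8=C9 and C6=C7), via lithium dienolate 9 (not isolated)
Conditions: LiN(i-Pr)2 (LDA), THF, −78 °C; PhNTf2, −78 → 0 °C
Reagents that add atoms: N-phenylbis(trifluoromethanesulfonimide), FC(F)(F)S(=O)(=O)N(c1ccccc1)S(=O)(=O)C(F)(F)F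
Why: With the α′ position quaternary, LDA can only remove a γ-proton at C6, and O-sulfonylation of the linear dienolate (enol triflate formation) should give the ring-B dienyl triflate.

Step 6
Reactants: 11 3-methylbut-3-en-1-ol
Product: 13 5,5-diethoxy-3-methylidenepentan-1-ol, via dilithio alkoxide 12 (not isolated)
Conditions: n-BuLi (2.2 equiv), TMEDA, Et2O, 0 → 23 °C; PhOCH(OEt)2, 0 → 23 °C; aq. NH4Cl
Reagents that add atoms: diethyl phenyl orthoformate, CCOC(OCC)Oc1ccccc1
Why: The allylic dianion of isoprenol has two equivalent allyl termini and should be formylated at carbon by the mixed orthoformate (Bodroux–Chichibabin-type acetal synthesis, phenoxide as leaving group).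

Step 7
Reactants: 13 5,5-diethoxy-3-methylidenepentan-1-ol
Product: 14 1,1-diethoxy-5-iodo-3-methylidenepentane
Conditions: I2, PPh3, imidazole, CH2Cl2, 0 °C
Reagents that add atoms: iodine, II
Why: Garegg–Samuelsson (Appel-type) iodination of the primary alcohol runs under buffered conditions that should spare the acetal and the alkene.

Step 8
Reactants: 14 1,1-diethoxy-5-iodo-3-methylidenepentane; 10 dienyl triflate
Product: 16 ring-B 6,8-diene carrying the C11–C16 chain on C9, via alkylzinc iodide 15 (not isolated)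
Conditions: Zn dust, LiCl, THF, 40 °C; 10, Pd(dppf)Cl2 (5 mol %), THF/NMP, 50 °C
Reagents that add atoms: none
Why: Zinc insertion into the primary iodide and Negishi sp3–sp2 coupling with the dienyl triflate should form C9–C11 and deliver the homoannular diene with defined double-bond positions.

Step 9
Reactants: 16 ring-B 6,8-diene
Product: 18 9α-hydroxy-7-en-6-one, via endoperoxide 17 (not isolated)
Conditions: O2, tetraphenylporphyrin (cat.), visible light, CH2Cl2, −30 °C; Et3N, 0 → 23 °C
Reagents that add atoms: oxygen, O=O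
Why: Singlet oxygen should add [4+2] to the cisoid ring diene far faster than it undergoes ene reactions, from the α-face opposite the pseudo-axial C20 and the C4 side chain, and the Kornblum–DeLaMare rearrangement (only C6 carries a hydrogen) then gives the C6 ketone and the 9α-hydroxyl.

Step 10
Reactants: 18 9α-hydroxy-7-en-6-one
Product: 20 spiro tetrahydrofuran–oxolane enone (9α,13:15,16-diepoxy-15-ethoxy), via hydroxymethyl tetrahydrofuran 19 (not isolated)
Conditions: Co(modp)2 (C24H36CoN2O8; modp = 1-morpholinocarbamoyl-4,4-dimethyl-1,3-pentanedionate; 10 mol %), O2 (1 atm), t-BuOOH (cat.), i-PrOH, 55 °C; PPTS, CH2Cl2, 23 °C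
Reagents that add atoms: oxygen, O=O
Why: Mukaiyama aerobic oxidative cyclisation (5-exo, chair-like transition state with the bulkier quaternary C10 arm of C9 pseudo-equatorial) should give the tetrahydrofuran with C16 trans to C10, which is the C13 configuration of the target, and acid then closes the oxolane by transacetalisation of C16–OH onto C15.

Step 11
Reactants: 20 spiro tetrahydrofuran–oxolane enone
Product: 22 8(17)-en-6-one, via potassium dienolate 21 (not isolated)
Conditions: KOt-Bu (3 equiv), t-BuOH/THF, 23 °C; inverse quench into AcOH/H2O, −20 °C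
Reagents that add atoms: none
Why: Deconjugation through the extended dienolate (only C17 offers γ-protons because C9 is quaternary) and kinetic α-protonation at C7 should give the exocyclic alkene, while reversible enolisation towards C5 leaves the more stable 5α-H epimer with C4 equatorial.

Step 12
Reactants: 22 8(17)-en-6-one
Product: 23 8(17)-en-6β-ol
Conditions: LiBH(s-Bu)3 (L-Selectride), THF, −78 °C; AcOH, −78 °C
Reagents that add atoms: none
Why: The bulky hydride should attack equatorially from the α-face, the β-axial trajectory being blocked by the axial C20, to give the axial 6β-alcohol.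

Step 13
Reactants: 23 8(17)-en-6β-ol
Product: 24 8β,17-epoxy-6β-ol
Conditions: VO(acac)2 (5 mol %), t-BuOOH (decane), CH2Cl2, 0 → 23 °C
Reagents that add atoms: tert-butyl hydroperoxide, CC(C)(C)OO
Why: Hydroxyl-directed vanadium-catalysed epoxidation of the homoallylic alcohol should deliver oxygen from the axial 6β-OH to the β-face of C8=C17, setting the 8β,17-oxirane.

Step 14
Reactants: 24 8β,17-epoxy-6β-ol
Product: 25 3,6β-diol
Conditions: Bu4NF, THF, 0 °C
Reagents that add atoms: none
Why: Fluoride cleavage of the primary silyl ether frees C3–OH only now, after the base and hydride steps that a leaving group on the arm would not have survived next to the C6 ketone.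

Step 15
Reactants: 25 3,6β-diol
Product: 26 C3 tosylate
Conditions: TsCl, Et3N, DMAP (cat.), CH2Cl2, 0 °C
Reagents that add atoms: p-toluenesulfonyl chloride, Cc1ccc(cc1)S(Cl)(=O)=O
Why: Sulfonylation should be selective for the unhindered primary alcohol, the axial 6β-OH being flanked 1,3-diaxially by C20 and the oxirane oxygen.

Step 16
Reactants: 26 C3 tosylate
Product: 27 6β-triethylsilyl ether
Conditions: Et3SiCl, Et3N, DMAP, CH2Cl2, 23 °C
Reagents that add atoms: chlorotriethylsilane, CC[Si](Cl)(CC)CC
Why: Silylation masks the 6β-oxygen so that it can neither be deprotonated nor attack the C19 carbonyl during the enolate step.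

Step 17
Reactants: 27 6β-triethylsilyl ether
Product: 28 19,20-diol
Conditions: H2 (1 atm), Pd/C, EtOAc, 23 °C
Reagents that add atoms: none
Why: Hydrogenolysis should remove both benzyl ethers; no alkene remains, and the tosylate, silyl ether, acetal and oxirane are stable to neutral Pd/C and hydrogen.

Step 18
Reactants: 28 19,20-diol
Product: 30 19,20-olide (δ-lactone, C4–H), via lactol 29 (not isolated)
Conditions: TEMPO (20 mol %), PhI(OAc)2, CH2Cl2, 23 °C
Reagents that add atoms: none
Why: In this oxidative lactonisation of a 1,5-diol the less hindered C19 carbinol should be oxidised first, the aldehyde is trapped by the neopentyl C20–OH as a lactol, and further oxidation gives the δ-lactone with its carbonyl at C19.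

Step 19
Reactants: 30 19,20-olide
Product: 32 ring-A-closed lactone (6β-OSiEt3, 15-ethoxy), via potassium enolate 31 (not isolated)
Conditions: KN(SiMe3)2 (KHMDS, 1.3 equiv), THF, −78 → 23 °C
Reagents that add atoms: none
Why: KHMDS removes the only acidic proton, C4–H, to give the endocyclic potassium ester enolate, whose α-carbon displaces the C3 tosylate in an intramolecular SN2 reaction; the closest known reaction type is the bridging alkylation of lactone and ketone enolates used to build bicyclo[3.3.1]nonanes. Ring A is closed in the 6-(enolexo)-exo-tet mode, which completes the 3-oxabicyclo[3.3.1]nonan-2-one core. The new quaternary stereocentre C4 is controlled by the tether: the C1–C3 arm is fixed α on C10 and axial on the cis-fused lactone ring, so C3 can reach only the enolate face syn to that arm, which places C18 α and keeps C19 β. Both C4 epimers of 30 converge on the same planar enolate, so the step is stereoconvergent. The selectivity needed is C- over O-alkylation and enolisation at C4 alone; O-alkylation would require a strained eight-membered ketene acetal, and 30 has no other enolisable or base-labile site because C6 is a silyl ether, C15 an acetal and the oxirane is neopentyl-like.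

Step 20
Reactants: 32 ring-A-closed lactone
Product: 33 6β-alcohol
Conditions: Bu4NF, AcOH, THF, 0 → 23 °C
Reagents that add atoms: none
Why: Buffered fluoride desilylation keeps the 6β-oxygen protonated, so it should not attack the nearby C19 carbonyl (translactonisation).

Step 21
Reactants: 33 6β-alcohol
Product: 34 6β-acetate (15-ethoxy acetal)
Conditions: Ac2O, DMAP, pyridine, CH2Cl2, 23 °C
Reagents that add atoms: acetic anhydride, CC(=O)OC(C)=O
Why: DMAP-catalysed acylation should acetylate the hindered axial alcohol promptly and under non-nucleophilic conditions that leave lactone, oxirane and acetal untouched.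

Step 22
Reactants: 34 6β-acetate
Product: 35 target
Conditions: Me3SiOTf, i-Pr2NEt, CH2Cl2, −40 → 0 °C
Reagents that add atoms: none
Why: Silyl triflate/amine elimination of an acetal to an enol ether: the cyclic acetal ionises to the oxocarbenium ion and the amine removes a C14 proton to give the 2,3-dihydrofuran, acetals ionising at low temperature much faster than the hindered oxirane is opened.

**Compound list**

1 | (R)-(−)-carvone | CC1=CC[C@H](CC1=O)C(=C)C | starting material
2 | lithium enolate of 1 (O–Li on C9, C9=C10) | [Li]OC1=C[C@H](C(C)=C)CC=C1C | intermediate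
3 | 10-(benzyloxymethyl)carvone, CH2OBn (C20) trans to the C5 isopropenyl group | O=C1C(C)=CC[C@@H](C(C)=C)[C@@H]1COCc2ccccc2 | intermediate
4 | lithium enolate of 3 (C9=C10) | [Li]OC1=C(COCc2ccccc2)[C@H](C(C)=C)CC=C1C | intermediate
5 | enone with quaternary C10: β-CH2OBn (cis to isopropenyl), α-[3-(tert-butyldimethylsilyloxy)propyl] arm (C1–C3) | O=C1C(C)=CC[C@@H](C(C)=C)[C@]1(COCc2ccccc2)CCCO[Si](C)(C)C(C)(C)C | intermediate
6 | B-(C19-alkyl)-9-borabicyclo[3.3.1]nonane adduct of 5 | O=C1C(C)=CC[C@@H](C(C)CB2C3CCCC2CCC3)[C@]1(COCc4ccccc4)CCCO[Si](C)(C)C(C)(C)C | intermediate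
7 | C19 primary alcohol [C5 side chain CH(CH3)CH2OH] | O=C1C(C)=CC[C@@H](C(C)CO)[C@]1(COCc2ccccc2)CCCO[Si](C)(C)C(C)(C)C | intermediate
8 | C19 benzyl ether of 7 | O=C1C(C)=CC[C@@H](C(C)COCc2ccccc2)[C@]1(COCc3ccccc3)CCCO[Si](C)(C)C(C)(C)C | intermediate
9 | lithium dienolate of 8 (O–Li on C9; C9=C8, C7=C6) | [Li]OC1=C(C)C=C[C@@H](C(C)COCc2ccccc2)[C@]1(COCc3ccccc3)CCCO[Si](C)(C)C(C)(C)C | intermediate
10 | dienyl triflate (C9–OTf; C8=C9, C6=C7) | FC(F)(F)S(=O)(=O)OC1=C(C)C=C[C@@H](C(C)COCc2ccccc2)[C@]1(COCc3ccccc3)CCCO[Si](C)(C)C(C)(C)C | intermediate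
11 | 3-methylbut-3-en-1-ol | CC(=C)CCO | starting material
12 | dilithio derivative of 11 (lithium alkoxide, 2-substituted allyllithium) | [Li]CC(=C)CCO[Li] | intermediate
13 | 5,5-diethoxy-3-methylidenepentan-1-ol | OCCC(=C)CC(OCC)OCC | intermediate
14 | 1,1-diethoxy-5-iodo-3-methylidenepentane | ICCC(=C)CC(OCC)OCC | intermediate
15 | (5,5-diethoxy-3-methylidenepentyl)zinc iodide | I[Zn]CCC(=C)CC(OCC)OCC | intermediate
16 | ring-B 6,8-diene with the C11–C16 chain (C13=C16H2, C15 diethyl acetal) on C9 | CCOC(OCC)CC(=C)CCC1=C(C)C=C[C@@H](C(C)COCc2ccccc2)[C@]1(COCc3ccccc3)CCCO[Si](C)(C)C(C)(C)C | intermediate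
17 | 6α,9α-endoperoxide (C7=C8) | CCOC(OCC)CC(=C)CC[C@@]12OO[C@@H](C=C1C)[C@@H](C(C)COCc3ccccc3)[C@]2(COCc4ccccc4)CCCO[Si](C)(C)C(C)(C)C | intermediate
18 | 9α-hydroxy-7-en-6-one | CCOC(OCC)CC(=C)CC[C@@]1(O)C(C)=CC(=O)[C@@H](C(C)COCc2ccccc2)[C@]1(COCc3ccccc3)CCCO[Si](C)(C)C(C)(C)C | intermediate
19 | 9α,13-epoxy (tetrahydrofuran) 16-alcohol with C15 diethyl acetal, C16 trans to C10 | O=C1C=C(C)[C@]2(CC[C@](CO)(CC(OCC)OCC)O2)[C@@](COCc3ccccc3)(CCCO[Si](C)(C)C(C)(C)C)[C@@H]1C(C)COCc4ccccc4 | intermediate
20 | spiro tetrahydrofuran–oxolane: 9α,13:15,16-diepoxy-15-ethoxy-7-en-6-one | O=C1C=C(C)[C@]2(CC[C@]3(CC(OCC)OC3)O2)[C@@](COCc4ccccc4)(CCCO[Si](C)(C)C(C)(C)C)[C@@H]1C(C)COCc5ccccc5 | intermediate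
21 | potassium dienolate of 20 (O–K on C6; C6=C7, C8=C17) | [K]OC1=CC(=C)[C@]2(CC[C@]3(CC(OCC)OC3)O2)[C@@](COCc4ccccc4)(CCCO[Si](C)(C)C(C)(C)C)[C@@H]1C(C)COCc5ccccc5 | intermediate
22 | 8(17)-en-6-one | O=C1CC(=C)[C@]2(CC[C@]3(CC(OCC)OC3)O2)[C@@](COCc4ccccc4)(CCCO[Si](C)(C)C(C)(C)C)[C@@H]1C(C)COCc5ccccc5 | intermediate
23 | 8(17)-en-6β-ol | O[C@@H]1CC(=C)[C@]2(CC[C@]3(CC(OCC)OC3)O2)[C@@](COCc4ccccc4)(CCCO[Si](C)(C)C(C)(C)C)[C@@H]1C(C)COCc5ccccc5 | intermediate
24 | 8β,17-epoxy-6β-ol | O[C@@H]1C[C@@]6(CO6)[C@]2(CC[C@]3(CC(OCC)OC3)O2)[C@@](COCc4ccccc4)(CCCO[Si](C)(C)C(C)(C)C)[C@@H]1C(C)COCc5ccccc5 | intermediate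
25 | 3,6β-diol (3-hydroxypropyl arm on C10) | O[C@@H]1C[C@@]6(CO6)[C@]2(CC[C@]3(CC(OCC)OC3)O2)[C@@](COCc4ccccc4)(CCCO)[C@@H]1C(C)COCc5ccccc5 | intermediate
26 | C3 p-toluenesulfonate of 25 | O[C@@H]1C[C@@]6(CO6)[C@]2(CC[C@]3(CC(OCC)OC3)O2)[C@@](COCc4ccccc4)(CCCOS(=O)(=O)c7ccc(C)cc7)[C@@H]1C(C)COCc5ccccc5 | intermediate
27 | 6β-O-triethylsilyl ether of 26 | CC[Si](CC)(CC)O[C@@H]1C[C@@]6(CO6)[C@]2(CC[C@]3(CC(OCC)OC3)O2)[C@@](COCc4ccccc4)(CCCOS(=O)(=O)c7ccc(C)cc7)[C@@H]1C(C)COCc5ccccc5 | intermediate
28 | 19,20-diol | CC[Si](CC)(CC)O[C@@H]1C[C@@]6(CO6)[C@]2(CC[C@]3(CC(OCC)OC3)O2)[C@@](CO)(CCCOS(=O)(=O)c4ccc(C)cc4)[C@@H]1C(C)CO | intermediate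
29 | 19,20-lactol (19-hydroxy-19,20-epoxide) | CC[Si](CC)(CC)O[C@@H]1C[C@@]6(CO6)[C@]2(CC[C@]3(CC(OCC)OC3)O2)[C@]7(CCCOS(=O)(=O)c4ccc(C)cc4)COC(O)C(C)[C@H]17 | intermediate
30 | 19,20-olide: δ-lactone cis-fused to ring B, C4–H, tosyloxypropyl arm on C10 | CC[Si](CC)(CC)O[C@@H]1C[C@@]6(CO6)[C@]2(CC[C@]3(CC(OCC)OC3)O2)[C@]7(CCCOS(=O)(=O)c4ccc(C)cc4)COC(=O)C(C)[C@H]17 | intermediate
31 | potassium enolate of 30 (C4=C19–OK) | CC[Si](CC)(CC)O[C@@H]1C[C@@]6(CO6)[C@]2(CC[C@]3(CC(OCC)OC3)O2)[C@]7(CCCOS(=O)(=O)c4ccc(C)cc4)COC(O[K])=C(C)[C@H]17 | intermediate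
32 | ring-A-closed lactone: 6β-triethylsilyloxy, 15-ethoxy-14,15-dihydro analogue of the target skeleton | CC[Si](CC)(CC)O[C@@H]1C[C@@]2(CO2)[C@]2(CC[C@]3(CC(OCC)OC3)O2)[C@]23CCC[C@](C)(C(=O)OC2)[C@H]13 | intermediate
33 | 6β-alcohol | O[C@@H]1C[C@@]2(CO2)[C@]2(CC[C@]3(CC(OCC)OC3)O2)[C@]23CCC[C@](C)(C(=O)OC2)[C@H]13 | intermediate
34 | 6β-acetate, 15-ethoxy acetal | CC(=O)O[C@@H]1C[C@@]2(CO2)[C@]2(CC[C@]3(CC(OCC)OC3)O2)[C@]23CCC[C@](C)(C(=O)OC2)[C@H]13 | intermediate
35 | CNP0173713.2 (6β-acetoxy-8β,17:9α,13:15,16-triepoxylabd-14-en-19,20-olide) | CC(=O)O[C@@H]1C[C@@]2(CO2)[C@]2(CC[C@]3(C=COC3)O2)[C@]23CCC[C@](C)(C(=O)OC2)[C@H]13 | target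

**Step count and risks**

Total: 22 steps. Longest linear sequence: 20 steps (steps 1–5 and 8–22, from (R)-carvone); the side-chain branch is steps 6–7.

Steps most likely to fail:

Step 10. The hindered tertiary 9α-hydroxyl may engage the cobalt catalyst sluggishly, and the facial selectivity of ring closure at C13 may be modest. The fallback sets out from 18. Iodoetherification with N-iodosuccinimide (CH2Cl2, 0 °C) should give the 16-iodo tetrahydrofuran F1 through the same chair-like 5-exo closure. Radical oxygenation of the neopentyl iodide (Bu3SnH, air, toluene, then PPh3) should then give alcohol 19, where the fallback rejoins the route; 19 is cyclised to 20 with PPTS as in step 10.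

Step 22. The silyl triflate may open the oxirane, or the elimination may stop at the oxocarbenium stage and return acetal on work-up. The fallback sets out from 34. Acetal exchange with benzeneselenol and PPTS (CH2Cl2, 23 °C) should give the 15-phenylselanyl oxolane F2. Oxidation with NaIO4 (NaHCO3, THF/H2O, 0 → 23 °C) forms the selenoxide, whose syn-elimination towards C14 should give 35 without any Lewis acid.

Step 8. Transmetallation and reductive elimination at the tetrasubstituted, neopentyl-flanked dienyl triflate may be slow, so that β-hydride elimination of the alkylpalladium species competes. The fallback reverses the polarity of the partners and sets out from 10 and 14. Miyaura borylation of 10 (B2pin2, Pd(dppf)Cl2, KOAc, dioxane, 80 °C) should give the dienyl pinacol boronate F3. Alkyl–alkenyl Suzuki–Miyaura coupling of this with iodide 14 (Pd(OAc)2, P(t-Bu)2Me, KOt-Bu, tert-amyl alcohol, 23 °C) rejoins the route at 16.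

Further compounds
F1 | step 10 | 16-iodo tetrahydrofuran (iodomethyl analogue of 19) | O=C1C=C(C)[C@]2(CC[C@](CI)(CC(OCC)OCC)O2)[C@@](COCc3ccccc3)(CCCO[Si](C)(C)C(C)(C)C)[C@@H]1C(C)COCc4ccccc4
F2 | step 22 | 15-phenylselanyl oxolane (Se,O-acetal analogue of 34) | CC(=O)O[C@@H]1C[C@@]2(CO2)[C@]2(CC[C@]3(CC([Se]c4ccccc4)OC3)O2)[C@]23CCC[C@](C)(C(=O)OC2)[C@H]13
F3 | step 8 | dienyl pinacol boronate (C9–Bpin analogue of 10) | CC4(C)OB(OC4(C)C)C1=C(C)C=C[C@@H](C(C)COCc2ccccc2)[C@]1(COCc3ccccc3)CCCO[Si](C)(C)C(C)(C)C
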